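The earlier runs and the new flask are simulated on assumed constants, and the scatter is random.

- In a one-step world X + L gives J and no other path takes L, so in the west flask, with cL = 0.240 M against cX = 0.48 M, L is the limiting reagent and J ends at 50.0% of the X charged.

common to all: X 0.48 M
- west: L 0.24 M; temperature 20 °C; the very flask that is asked about, followed so far
- east: L 0.24 M; temperature 26 °C; run made earlier
- flask: L 0.240 M; temperature 20 °C; time 40 h

| run | time / h | J / % | X / % |
|---|---|---|---|
| west | 5.00 | 19.6 | 23.1 |
| west | 10.0 | 20.1 | 22.9 |
| west | 15.0 | 19.6 | 24.7 |
| west | 20.0 | 20.7 | 24.9 |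
| west | 25.0 | 20.4 | 24.3 |
| west | 30.0 | 20.0 | 23.0 |
| east | 5.00 | 16.7 | 27.6 |
| east | 10.0 | 16.0 | 28.9 |
| east | 15.0 | 16.0 | 28.7 |
| east | 20.0 | 15.8 | 28.1 |
| east | 25.0 | 15.4 | 27.4 |
| east | 30.0 | 16.0 | 26.3 |

(scatter of a reading: 0.5 percentage points)

- J, in percent of the X first charged, at 40 h
- the option that brings most further J ("none" if no option brings more than 2 percentage points) (Sunday's / Thursday's / Wednesday's / Saturday's / none)
- J present, with what was taken out counted in, in percent of the X first charged, after Wednesday's
- J present, with what was taken out counted in, in percent of the X first charged, after Saturday's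

- Sunday's: at 40 h add L, 100% of the amount charged, then wait 12 h
- Thursday's: at 40 h take out 90% of the J then present, then wait 12 h
- Wednesday's: at 40 h raise the temperature by 10 K, then wait 12 h
- Saturday's: change nothing and wait 12 h more

- solid, in amounts per volume of the solution: X
- J that was removed still counts
- the earlier runs were read with a standard deviation of 0.5 percentage points
- at the start none of X is in solution
- additions bring no volume worth counting

- The opposite extreme is a flask where L goes entirely some other way, and there J stays at zero. I place the real flask between the two, because the west readings of J average 20.1% and stay flat from 5.00 h to 30.0 h, while solid X still reads 23.0%.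
- So I name one quantity, the L share: the concentration of J made per concentration of L charged, read from the west run as 40.1%. The east run, with J averaging 16.0%, gives a smaller share, 32.0%.
- I commit to this reading: L has reacted before the first reading, partly to J and partly along a rival path. The flat readings don't tell this apart from a reversible stop.
- On that reading, J at 40 h stays near 20.1%. Saturday's, Thursday's and Wednesday's bring no new L, so I expect J to stay there after each of them, while Sunday's adds 100% of the L charge and at the same share gains 20 percentage points.
- The forecast gives 20.1%, Sunday's, 13.6% after Wednesday's and 20.1% after Saturday's, on the ground “lower when warmer, so this is an exothermic equilibrium”, and after Wednesday's it stands lower than my reckoning.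
- The flask gives 20.0%, Sunday's with a gain of 46 points, 20.0% after Wednesday's and 20.0% after Saturday's.

    D + L + Q → J + 2 Q (k = 0.170 M⁻² s⁻¹, Ea = 39.0 kJ mol⁻¹)
    D + L → J + Q (k = 2.40 × 10⁻⁵ M⁻¹ s⁻¹, Ea = 68.0 kJ mol⁻¹)
    X ⇌ D, rate k3*(cs3 - [D]) while solid is left; crystals form when [D] > cs3 (solubility = 0.270 M, k = 0.00170 s⁻¹)
    2 L → Z (k = 0.00210 M⁻¹ s⁻¹, Ea = 65.0 kJ mol⁻¹)
    (constants at 20 °C)

- Free L in the flask stands at 0% at 40.0 h, and it was under a fiftieth of its charge by 0.688 h. The share doesn't carry to Sunday's, which gains 46 points where I reckoned 20 points. Nor does it carry unchanged to the neighbour flask with 0.060 M of L: my share gives 5.01% of J, but that neighbour reaches 7.21%, a share of 57.7%, with L at 0%. Left ten times as long, J in the flask does not change: at 400 h J stands at 20.0%, an L share of 40.0%.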